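**Retrosynthetic overview**
1. The target is reached from its 7,4'-dibenzyl ether by debenzylation. The C3 stereocentre, alpha to the C4 ketone, is set late on the flat isoflavone by asymmetric transfer hydrogenation with dynamic kinetic resolution (the laboratory counterpart of isoflavone reductase), followed by re-oxidation at C4.
2. The 6-prenyl group comes from a 6-bromoisoflavone by Stille coupling; bromine holds the place of the oxidant-sensitive alkene through the key step.
3. The 6-bromoisoflavone comes from a 2'-hydroxychalcone by a biomimetic oxidative 1,2-shift of ring B (as isoflavone synthase does), then closure of ring C by attack of the ring A phenol oxygen O1 on the cationic C2. Ring C is the only ring made; rings A and B are bought.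
4. The chalcone comes from a ring A acetophenone (from 4-bromoresorcinol) and a ring B aldehyde (from 2,5-dimethoxybenzaldehyde) by Claisen–Schmidt condensation.
5. Enabling feature: ring B on C3 carries oxygen para and ortho to its point of attachment, so it migrates readily. After the shift, C2 is an aldehyde-level carbon placed 1,5 to O1, which sits on ring A ortho to the C4 acyl group, so O1–C2 closure is a favoured six-ring acetal closure.

Key step: step 7

Remark: BF3·OEt2 (step 1), KOH (step 6) and TsOH (step 7) are promoters that the balanced equations return unchanged, and K2CO3 in step 3 is catalytic.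

**Step 1**
Reactants: 1 4-bromoresorcinol (4-bromobenzene-1,3-diol)
Product: 2 1-(5-bromo-2,4-dihydroxyphenyl)ethan-1-one
Conditions: AcOH, BF3·OEt2, 90 °C
Reagents that add atoms: acetic acid, CC(=O)O
Why: Nencki-type Friedel–Crafts acylation (through the O-acetate and a Fries shift) should go to the ring carbon para to one hydroxyl and ortho to the other, because the carbon between the two hydroxyls is crowded and the carbon next to bromine is not activated, so bromine ends at the future C6 and the acetyl group at the future C4a.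

**Step 2**
Reactants: 2 1-(5-bromo-2,4-dihydroxyphenyl)ethan-1-one
Product: 3 1-[4-(benzyloxy)-5-bromo-2-hydroxyphenyl]ethan-1-one
Conditions: BnBr (1.05 equiv), K2CO3, acetone, reflux
Reagents that add atoms: benzyl bromide, BrCc1ccccc1
Why: Williamson etherification should be selective for the 4-hydroxyl, because the 2-hydroxyl is held in a hydrogen bond to the ketone and is far less nucleophilic.

**Step 3**
Reactants: 4 2,5-dimethoxybenzaldehyde
Product: 6 2,5-dimethoxyphenol, via 2,5-dimethoxyphenyl formate 5 (not isolated)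
Conditions: mCPBA, CH2Cl2, 0 °C → rt; then K2CO3 (cat.), MeOH, rt
Reagents that add atoms: mCPBA, O=C(OO)c1cccc(Cl)c1
Why: Dakin-type Baeyer–Villiger oxidation, in which the electron-rich aryl group migrates in the Criegee adduct in preference to hydride to give formate 5, which methanol then transesterifies to the phenol.

**Step 4**
Reactants: 6 2,5-dimethoxyphenol
Product: 7 2-(benzyloxy)-1,4-dimethoxybenzene
Conditions: BnBr, K2CO3, DMF, 50 °C
Reagents that add atoms: benzyl bromide, BrCc1ccccc1
Why: Williamson etherification of the only phenol, giving a protecting group that survives the acidic, basic and oxidative steps up to step 11.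

**Step 5**
Reactants: 7 2-(benzyloxy)-1,4-dimethoxybenzene
Product: 9 4-(benzyloxy)-2,5-dimethoxybenzaldehyde, via aryl iminium chloride 8 (not isolated)
Conditions: POCl3, DMF, 0 → 70 °C; then ice-water
Reagents that add atoms: N,N-dimethylformamide, CN(C)C=O; water, O
Why: Vilsmeier–Haack formylation should take place para to the benzyloxy group and ortho to a methoxy group, the same site at which 1,2,4-trimethoxybenzene is formylated, because the other doubly activated carbon lies between two alkoxy groups.

**Step 6**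
Reactants: 3 1-[4-(benzyloxy)-5-bromo-2-hydroxyphenyl]ethan-1-one; 9 4-(benzyloxy)-2,5-dimethoxybenzaldehyde
Product: 10 (E)-1-[4-(benzyloxy)-5-bromo-2-hydroxyphenyl]-3-[4-(benzyloxy)-2,5-dimethoxyphenyl]prop-2-en-1-one
Conditions: KOH (50% aq.), EtOH, rt; dilute HCl work-up
Reagents that add atoms: none
Why: Claisen–Schmidt condensation, in which aldol addition of the methyl ketone enolate and E1cB loss of water should give the conjugated E-alkene, with the chelated 2'-hydroxychalcone not closing to a flavanone at room temperature.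

**Step 7**
Reactants: 10 (E)-1-[4-(benzyloxy)-5-bromo-2-hydroxyphenyl]-3-[4-(benzyloxy)-2,5-dimethoxyphenyl]prop-2-en-1-one
Product: 13 7-(benzyloxy)-3-[4-(benzyloxy)-2,5-dimethoxyphenyl]-6-bromo-4H-chromen-4-one, via dimethyl acetal 11 (not isolated), via 2-methoxyisoflavanone 12 (not isolated)
Conditions: Tl(NO3)3·3H2O (1.1 equiv), MeOH, rt; then TsOH·H2O (cat.), 60 °C, same flask
Reagents that add atoms: none
Why: Trivalent thallium should add as an electrophile to the electron-rich styrene-type C=C of 10 with methanol entering at the benzylic carbon, and loss of monovalent thallium from the alpha carbon is assisted by ring B, which bridges as a phenonium ion and shifts from the beta to the alpha carbon, the methoxy-stabilised cation left behind being trapped as dimethyl acetal 11. Acid then ionises 11, and the ring A phenol oxygen attacks the oxocarbenium carbon, closing ring C through the O1–C2 bond in a 6-exo-trig mode to give cyclic acetal 12, from which loss of methanol across C2–C3 leaves the 4-pyranone of 13. The closest known reaction type is the thallium trinitrate oxidative rearrangement of 2'-hydroxychalcones to isoflavones, which parallels the aryl shift of isoflavone synthase. No stereocentre remains, because C3 ends sp2 and is set in step 9. The step needs aryl migration to win over 5-exo attack of the phenol on the thallated carbon (the aurone pathway) and over oxidation of ring B; the para-benzyloxy and ortho-methoxy groups raise the migratory aptitude of ring B, all ring B oxygens are capped as ethers, and the prenyl alkene, which would be oxythallated, is still represented by bromine.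

**Step 8**
Reactants: 13 7-(benzyloxy)-3-[4-(benzyloxy)-2,5-dimethoxyphenyl]-6-bromo-4H-chromen-4-one
Product: 14 7-(benzyloxy)-3-[4-(benzyloxy)-2,5-dimethoxyphenyl]-6-(3-methylbut-2-en-1-yl)-4H-chromen-4-one
Conditions: Bu3Sn(CH2CH=CMe2), Pd(PPh3)4 (5 mol %), DMF, 100 °C
Reagents that add atoms: tributyl(3-methylbut-2-en-1-yl)stannane, CCCC[Sn](CCCC)(CCCC)CC=C(C)C
Why: Stille coupling, in which zerovalent palladium inserts into the C6–Br bond and the allyl palladium species formed after transmetallation should reductively eliminate at its less substituted terminus to give the linear prenyl arene, under neutral conditions that leave the base-sensitive pyranone closed.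

**Step 9**
Reactants: 14 7-(benzyloxy)-3-[4-(benzyloxy)-2,5-dimethoxyphenyl]-6-(3-methylbut-2-en-1-yl)-4H-chromen-4-one
Product: 16 (3S,4S)-7-(benzyloxy)-3-[4-(benzyloxy)-2,5-dimethoxyphenyl]-6-(3-methylbut-2-en-1-yl)-3,4-dihydro-2H-chromen-4-ol (3,4-cis), via racemic isoflavanone 15 (not isolated)
Conditions: RuCl[(S,S)-TsDPEN](p-cymene) (5 mol %), HCO2H/Et3N (5:2), EtOAc, 40 °C
Reagents that add atoms: none
Why: Noyori–Ikariya asymmetric transfer hydrogenation, in which conjugate hydride transfer to C2 gives racemic 15 whose C3 epimerises quickly through the enol under Et3N, while the (S,S) catalyst, which gives (4S) carbinols from 4-chromanones, should reduce only the (3S) ketone at a useful rate with hydride entering anti to the 3-aryl group, so that C3 (S) and the temporary C4 (S) centre are set together by dynamic kinetic resolution and the unpolarised prenyl alkene is left alone.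

**Step 10**
Reactants: 16 (3S,4S)-7-(benzyloxy)-3-[4-(benzyloxy)-2,5-dimethoxyphenyl]-6-(3-methylbut-2-en-1-yl)-3,4-dihydro-2H-chromen-4-ol
Product: 17 (3S)-7-(benzyloxy)-3-[4-(benzyloxy)-2,5-dimethoxyphenyl]-6-(3-methylbut-2-en-1-yl)-2,3-dihydro-4H-chromen-4-one
Conditions: Dess–Martin periodinane, CH2Cl2, 0 °C → rt
Reagents that add atoms: none
Why: Dess–Martin oxidation of the benzylic alcohol runs without base, so the C4 ketone should be restored without enolisation and the C3 configuration set in step 9 should be kept.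

**Step 11**
Reactants: 17 (3S)-7-(benzyloxy)-3-[4-(benzyloxy)-2,5-dimethoxyphenyl]-6-(3-methylbut-2-en-1-yl)-2,3-dihydro-4H-chromen-4-one
Product: 18 (3S)-7-hydroxy-3-(4-hydroxy-2,5-dimethoxyphenyl)-6-(3-methylbut-2-en-1-yl)-2,3-dihydro-4H-chromen-4-one
Conditions: BCl3 (1 M in CH2Cl2), C6HMe5, CH2Cl2, −78 °C; MeOH/CHCl3 quench at −78 °C, aqueous work-up
Reagents that add atoms: none
Why: Lewis acid debenzylation with pentamethylbenzene as a non-basic cation scavenger should cleave both aryl benzyl ethers at low temperature by Friedel–Crafts transfer of the benzyl cations, while the non-chelated methyl ethers, the prenyl alkene and the base-labile C3 stereocentre are not touched.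

**Compound list**
1 | 4-bromobenzene-1,3-diol (4-bromoresorcinol) | Oc1ccc(Br)c(O)c1 | starting material
2 | 1-(5-bromo-2,4-dihydroxyphenyl)ethan-1-one | CC(=O)c1cc(Br)c(O)cc1O | intermediate
3 | 1-[4-(benzyloxy)-5-bromo-2-hydroxyphenyl]ethan-1-one | CC(=O)c1cc(Br)c(OCc2ccccc2)cc1O | intermediate
4 | 2,5-dimethoxybenzaldehyde | COc1ccc(OC)c(C=O)c1 | starting material
5 | 2,5-dimethoxyphenyl formate | COc1ccc(OC)c(OC=O)c1 | intermediate
6 | 2,5-dimethoxyphenol | COc1ccc(OC)c(O)c1 | intermediate
7 | 2-(benzyloxy)-1,4-dimethoxybenzene | COc1ccc(OC)c(OCc2ccccc2)c1 | intermediate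
8 | N-{[4-(benzyloxy)-2,5-dimethoxyphenyl]methylidene}-N-methylmethanaminium chloride | C[N+](C)=Cc1cc(OC)c(OCc2ccccc2)cc1OC.[Cl-] | intermediate
9 | 4-(benzyloxy)-2,5-dimethoxybenzaldehyde | O=Cc1cc(OC)c(OCc2ccccc2)cc1OC | intermediate
10 | (E)-1-[4-(benzyloxy)-5-bromo-2-hydroxyphenyl]-3-[4-(benzyloxy)-2,5-dimethoxyphenyl]prop-2-en-1-one | O=C(/C=C/c1cc(OC)c(OCc2ccccc2)cc1OC)c1cc(Br)c(OCc2ccccc2)cc1O | intermediate
11 | racemic 1-[4-(benzyloxy)-5-bromo-2-hydroxyphenyl]-2-[4-(benzyloxy)-2,5-dimethoxyphenyl]-3,3-dimethoxypropan-1-one | COC(OC)C(c1cc(OC)c(OCc2ccccc2)cc1OC)C(=O)c1cc(Br)c(OCc2ccccc2)cc1O | intermediate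
12 | 7-(benzyloxy)-3-[4-(benzyloxy)-2,5-dimethoxyphenyl]-6-bromo-2-methoxy-2,3-dihydro-4H-chromen-4-one (racemic, mixture of diastereomers) | COC1Oc2cc(OCc3ccccc3)c(Br)cc2C(=O)C1c1cc(OC)c(OCc2ccccc2)cc1OC | intermediate
13 | 7-(benzyloxy)-3-[4-(benzyloxy)-2,5-dimethoxyphenyl]-6-bromo-4H-chromen-4-one | COc1cc(-c2coc3cc(OCc4ccccc4)c(Br)cc3c2=O)c(OC)cc1OCc1ccccc1 | intermediate
14 | 7-(benzyloxy)-3-[4-(benzyloxy)-2,5-dimethoxyphenyl]-6-(3-methylbut-2-en-1-yl)-4H-chromen-4-one | COc1cc(-c2coc3cc(OCc4ccccc4)c(CC=C(C)C)cc3c2=O)c(OC)cc1OCc1ccccc1 | intermediate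
15 | racemic 7-(benzyloxy)-3-[4-(benzyloxy)-2,5-dimethoxyphenyl]-6-(3-methylbut-2-en-1-yl)-2,3-dihydro-4H-chromen-4-one | COc1cc(C2COc3cc(OCc4ccccc4)c(CC=C(C)C)cc3C2=O)c(OC)cc1OCc1ccccc1 | intermediate
16 | (3S,4S)-7-(benzyloxy)-3-[4-(benzyloxy)-2,5-dimethoxyphenyl]-6-(3-methylbut-2-en-1-yl)-3,4-dihydro-2H-chromen-4-ol (3,4-cis) | COc1cc([C@H]2COc3cc(OCc4ccccc4)c(CC=C(C)C)cc3[C@H]2O)c(OC)cc1OCc1ccccc1 | intermediate
17 | (3S)-7-(benzyloxy)-3-[4-(benzyloxy)-2,5-dimethoxyphenyl]-6-(3-methylbut-2-en-1-yl)-2,3-dihydro-4H-chromen-4-one | COc1cc([C@H]2COc3cc(OCc4ccccc4)c(CC=C(C)C)cc3C2=O)c(OC)cc1OCc1ccccc1 | intermediate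
18 | (3S)-7-hydroxy-3-(4-hydroxy-2,5-dimethoxyphenyl)-6-(3-methylbut-2-en-1-yl)-2,3-dihydro-4H-chromen-4-one | COc1cc([C@H]2COc3cc(O)c(CC=C(C)C)cc3C2=O)c(OC)cc1O | target

**Step count**
Total: 11 steps. Longest linear sequence: 9 steps (steps 3 to 11).

**Steps most likely to fail**

Step 7. The trivalent thallium oxidant may attack the hydroquinone-type ring B, or the phenol may close on the thallated carbon in a 5-exo mode before ring B migrates. The fallback sets out from 3 and 7 and comes back at 13; it replaces the aryl shift by a cross-coupling. Ketone 3 is condensed with DMF dimethyl acetal (toluene, 90 °C) to the enaminone (E)-1-[4-(benzyloxy)-5-bromo-2-hydroxyphenyl]-3-(dimethylamino)prop-2-en-1-one F1. Iodine in MeOH at rt should cyclise it, again by O1–C2 closure, to 7-(benzyloxy)-6-bromo-3-iodo-4H-chromen-4-one F2. Ether 7 is brominated para to the benzyloxy group (NBS, MeCN, 0 °C) to 1-(benzyloxy)-4-bromo-2,5-dimethoxybenzene F3. Bromine–lithium exchange and borylation (n-BuLi, THF, −78 °C; B(OiPr)3; aq. NH4Cl) give [4-(benzyloxy)-2,5-dimethoxyphenyl]boronic acid F4. Suzuki–Miyaura coupling of the two (Pd(PPh3)4, Na2CO3, DME/H2O, 60 °C) should engage the C3–I bond before the C6–Br bond and give 13.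

Step 9. Hydride transfer from the ruthenium hydride to C2 of the electron-rich chromone may be too slow, so the cascade stalls or the catalyst decays before the ketone stage; the acidic medium may also ionise the benzylic carbinol. The fallback sets out from 14 and comes back at 16; it separates the two reductions and forms no compound outside the list (F0). Conjugate reduction of 14 with LiBH(s-Bu)3 (1.1 equiv, THF, −78 °C, NH4Cl quench) should give racemic isoflavanone 15, which is now isolated. Transfer hydrogenation of 15 with the same (S,S) catalyst then only has to carry out the ketone reduction with dynamic kinetic resolution to reach 16.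

Step 11. The boron Lewis acid may promote enolisation at C3 with partial loss of configuration, or the acid may add the freed 7-hydroxyl to the prenyl alkene. The fallback sets out from 13 and comes back at 18; it exchanges the benzyl ethers for silyl ethers while the molecule is still flat and prenyl-free. BCl3/C6HMe5 (CH2Cl2, −78 → 0 °C) should debenzylate 13 to 6-bromo-7-hydroxy-3-(4-hydroxy-2,5-dimethoxyphenyl)-4H-chromen-4-one F5. TIPSCl and imidazole in DMF give the bis(triisopropylsilyl) ether F6. Stille prenylation as in step 8 gives the silylated prenyl isoflavone F7, transfer hydrogenation as in step 9 gives the silylated (3S,4S)-isoflavan-4-ol F8, and Dess–Martin oxidation as in step 10 gives the silylated (3S)-isoflavanone F9. Et3N·3HF (THF, 0 °C), a non-basic fluoride source, should then release 18.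

**Further compounds**
F1 | step 7 | (E)-1-[4-(benzyloxy)-5-bromo-2-hydroxyphenyl]-3-(dimethylamino)prop-2-en-1-one | CN(C)/C=C/C(=O)c1cc(Br)c(OCc2ccccc2)cc1O
F2 | step 7 | 7-(benzyloxy)-6-bromo-3-iodo-4H-chromen-4-one | O=c1c(I)coc2cc(OCc3ccccc3)c(Br)cc12
F3 | step 7 | 1-(benzyloxy)-4-bromo-2,5-dimethoxybenzene | COc1cc(OCc2ccccc2)c(OC)cc1Br
F4 | step 7 | [4-(benzyloxy)-2,5-dimethoxyphenyl]boronic acid | COc1cc(OCc2ccccc2)c(OC)cc1B(O)O
F0 | step 9 | none | none
F5 | step 11 | 6-bromo-7-hydroxy-3-(4-hydroxy-2,5-dimethoxyphenyl)-4H-chromen-4-one | COc1cc(-c2coc3cc(O)c(Br)cc3c2=O)c(OC)cc1O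
F6 | step 11 | 6-bromo-3-{2,5-dimethoxy-4-[(triisopropylsilyl)oxy]phenyl}-7-[(triisopropylsilyl)oxy]-4H-chromen-4-one | COc1cc(-c2coc3cc(O[Si](C(C)C)(C(C)C)C(C)C)c(Br)cc3c2=O)c(OC)cc1O[Si](C(C)C)(C(C)C)C(C)C
F7 | step 11 | 3-{2,5-dimethoxy-4-[(triisopropylsilyl)oxy]phenyl}-6-(3-methylbut-2-en-1-yl)-7-[(triisopropylsilyl)oxy]-4H-chromen-4-one | COc1cc(-c2coc3cc(O[Si](C(C)C)(C(C)C)C(C)C)c(CC=C(C)C)cc3c2=O)c(OC)cc1O[Si](C(C)C)(C(C)C)C(C)C
F8 | step 11 | (3S,4S)-3-{2,5-dimethoxy-4-[(triisopropylsilyl)oxy]phenyl}-6-(3-methylbut-2-en-1-yl)-7-[(triisopropylsilyl)oxy]-3,4-dihydro-2H-chromen-4-ol | COc1cc([C@H]2COc3cc(O[Si](C(C)C)(C(C)C)C(C)C)c(CC=C(C)C)cc3[C@H]2O)c(OC)cc1O[Si](C(C)C)(C(C)C)C(C)C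
F9 | step 11 | (3S)-3-{2,5-dimethoxy-4-[(triisopropylsilyl)oxy]phenyl}-6-(3-methylbut-2-en-1-yl)-7-[(triisopropylsilyl)oxy]-2,3-dihydro-4H-chromen-4-one | COc1cc([C@H]2COc3cc(O[Si](C(C)C)(C(C)C)C(C)C)c(CC=C(C)C)cc3C2=O)c(OC)cc1O[Si](C(C)C)(C(C)C)C(C)C
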